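**Retrosynthetic overview**
- Robustol 21 comes from its ring-B dimethyl ether 20 by BBr3 demethylation.
- 20 comes from the acyclic cyclobutenone 17, which carries an aryl ethynyl ether: one thermal cyclobutenone/ynol-ether benzannulation builds ring A and closes the 22-membered ring together. The ynol ether supplies the diaryl ether oxygen and the cyclobutenone carbonyl becomes the ring-A OH.
- 17 comes from alkyne 9: the four-membered ring is made by dichloroketene [2+2] cycloaddition, and the ynol ether is unmasked from a 1,2-dichlorovinyl ether while the ketone is held as its alcohol.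
- 9 comes from ester 4, made by cross-metathesis of 4-allyl-2,6-dimethoxyphenol with methyl erucate; the ester carbon becomes C5 of ring A.
- Ring order: ring B is bought; the cyclobutenone is formed in step 4; ring A and the macrocycle form together in step 7.

Assumption: the target SMILES has no stereocentre and no stereogenic double bond, so robustol is achiral and no asymmetric step is needed.

**Route**

Step 1
Reactants: 1 4-allyl-2,6-dimethoxyphenol; 2 methyl (Z)-docos-13-enoate (methyl erucate)
Product: 4 methyl 15-(4-hydroxy-3,5-dimethoxyphenyl)pentadecanoate, via alkenyl ester 3 (not isolated)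
Conditions: RuCl2(=CHPh)(H2IMes)(PCy3) (second-generation Grubbs catalyst, 3 mol%), 1 (3 equiv), CH2Cl2, 40 °C; then MeOH, Pd/C, H2 (1 atm), rt
Reagents that add atoms: none
Why: Olefin cross-metathesis of the allyl arene with the internal olefin of 2 joins the three allyl carbons to the (CH2)11CO2Me half of erucate (dec-1-ene is lost), and hydrogenation in the same pot removes the E/Z mixture, so no stereochemistry is carried on.

Step 2
Reactants: 4 methyl 15-(4-hydroxy-3,5-dimethoxyphenyl)pentadecanoate; 5 trichloroethylene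
Product: 6 methyl 15-{4-[(E)-1,2-dichlorovinyloxy]-3,5-dimethoxyphenyl}pentadecanoate
Conditions: 5 (3 equiv), K2CO3, DMF, 70 °C
Reagents that add atoms: none
Why: Base-mediated elimination of HCl from trichloroethylene gives dichloroacetylene, to which the phenoxide adds anti (elimination–addition O-vinylation), giving the (E)-1,2-dichlorovinyl ether as a robust masked ynol ether.

Step 3
Reactants: 6 methyl 15-{4-[(E)-1,2-dichlorovinyloxy]-3,5-dimethoxyphenyl}pentadecanoate; 7 dimethyl (1-diazo-2-oxopropyl)phosphonate (Ohira–Bestmann reagent)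
Product: 9 2-[(E)-1,2-dichlorovinyloxy]-5-(hexadec-15-yn-1-yl)-1,3-dimethoxybenzene, via aldehyde 8 (not isolated)
Conditions: DIBAL-H (1.1 equiv), CH2Cl2, −78 °C; then MeOH, K2CO3, 7, −78 °C → rt
Reagents that add atoms: none
Why: DIBAL-H half-reduction of the methyl ester followed in the same flask by Seyferth–Gilbert homologation (Ohira–Bestmann variant) turns the ester carbon into the internal carbon of a terminal alkyne, and the dichlorovinyl ether tolerates both hydride at −78 °C and K2CO3/MeOH.

Step 4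
Reactants: 9 2-[(E)-1,2-dichlorovinyloxy]-5-(hexadec-15-yn-1-yl)-1,3-dimethoxybenzene; 10 trichloroacetyl chloride
Product: 12 4,4-dichloro-3-(14-{4-[(E)-1,2-dichlorovinyloxy]-3,5-dimethoxyphenyl}tetradecyl)cyclobut-2-en-1-one, via dichloroketene 11 (not isolated)
Conditions: 10 (2 equiv, slow addition), Zn–Cu couple, Et2O/DME, rt
Reagents that add atoms: none
Why: Ketene–alkyne [2+2] cycloaddition of dichloroketene (made by zinc dechlorination of 10) bonds the ketene carbonyl carbon to the terminal alkyne carbon, giving the 3-substituted cyclobutenone, while the electron-poor dichlorovinyl ether and the arene do not react.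

Step 5
Reactants: 12 4,4-dichloro-3-(14-{4-[(E)-1,2-dichlorovinyloxy]-3,5-dimethoxyphenyl}tetradecyl)cyclobut-2-en-1-one
Product: 13 3-(14-{4-[(E)-1,2-dichlorovinyloxy]-3,5-dimethoxyphenyl}tetradecyl)cyclobut-2-en-1-one
Conditions: Zn dust, AcOH, TMEDA, EtOH, 0 °C → rt
Reagents that add atoms: none
Why: Reductive dechlorination of the α,α-dichloroketone by zinc in buffered acetic acid gives the 3-alkylcyclobutenone, and the vinylic C–Cl bonds of the dichlorovinyl ether are not reduced.

Step 6
Reactants: 13 3-(14-{4-[(E)-1,2-dichlorovinyloxy]-3,5-dimethoxyphenyl}tetradecyl)cyclobut-2-en-1-one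
Product: 16 3-{14-[4-(ethynyloxy)-3,5-dimethoxyphenyl]tetradecyl}cyclobut-2-en-1-ol (racemic), via aluminium cyclobutenolate 14 (not isolated), via lithium acetylide 15 (not isolated)
Conditions: DIBAL-H (1.1 equiv), THF, −78 °C; then n-BuLi (4 equiv), −78 °C, 1 h; MeOH at −78 °C, then aq Rochelle salt, 0 °C
Reagents that add atoms: none
Why: 1,2-Reduction of the enone masks the carbonyl as an aluminium alkoxide that survives n-BuLi, which then converts the dichlorovinyl ether into the lithium alkynyl ether by dehydrochlorination and chlorine–lithium exchange (ynol ether synthesis from a 1,2-dichlorovinyl ether); the carbinol centre is racemic and is removed in step 7.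

Step 7
Reactants: 16 3-{14-[4-(ethynyloxy)-3,5-dimethoxyphenyl]tetradecyl}cyclobut-2-en-1-ol
Product: 20 robustol ring-B di-O-methyl ether (macrocycle with free OH on ring A), via cyclobutenone 17 (not isolated), via vinylketene 18 (not isolated), via bicyclic cyclobutenone 19 (not isolated)
Conditions: MnO2 (15 equiv), toluene, rt, 2 h; filter through Celite; dilute with degassed toluene to 1 mM; 110 °C, 36 h
Reagents that add atoms: none
Why: Proposed new method: a macrocyclising version of the cyclobutenone–alkynyl ether (Danheiser) benzannulation, which is known intermolecularly for 3-alkylcyclobutenones and alkoxyalkynes and gives 5-alkylresorcinol monoethers; after MnO2 oxidation of the allylic alcohol, 17 opens reversibly (4π) to vinylketene 18, the ketene adds [2+2] to the tethered aryl ynol ether with its carbonyl carbon on the unsubstituted alkyne carbon (this closes the 22-membered ring and fixes the 1,3,5-pattern) to give 19, and 4π opening, 6π electrocyclisation and tautomerisation then give the phenol, so ring A and the macrocycle form in one operation; high dilution is tolerated because 18 simply reverts to 17 until it meets the alkyne, and no stereocentre remains.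

Step 8
Reactants: 20 robustol ring-B di-O-methyl ether
Product: 21 robustol
Conditions: BBr3 (5 equiv), CH2Cl2, −78 → 0 °C; H2O
Reagents that add atoms: none
Why: Lewis-acid cleavage of the two aryl methyl ethers by BBr3 frees the ring-B hydroxyls, while the diaryl ether and the saturated chain are inert.

**Compound list**
1 | 4-allyl-2,6-dimethoxyphenol | C=CCc1cc(OC)c(O)c(OC)c1 | starting material
2 | methyl (Z)-docos-13-enoate (methyl erucate) | CCCCCCCC/C=C\CCCCCCCCCCCC(=O)OC | starting material
3 | methyl (E)-15-(4-hydroxy-3,5-dimethoxyphenyl)pentadec-13-enoate (E/Z mixture, E shown) | COC(=O)CCCCCCCCCCC/C=C/Cc1cc(OC)c(O)c(OC)c1 | intermediate (not isolated)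
4 | methyl 15-(4-hydroxy-3,5-dimethoxyphenyl)pentadecanoate | COC(=O)CCCCCCCCCCCCCCc1cc(OC)c(O)c(OC)c1 | intermediate
5 | trichloroethylene | ClC=C(Cl)Cl | starting material
6 | methyl 15-{4-[(E)-1,2-dichlorovinyloxy]-3,5-dimethoxyphenyl}pentadecanoate | COC(=O)CCCCCCCCCCCCCCc1cc(OC)c(O/C(Cl)=C\Cl)c(OC)c1 | intermediate
7 | dimethyl (1-diazo-2-oxopropyl)phosphonate | CC(=O)C(=[N+]=[N-])P(=O)(OC)OC | starting material
8 | 15-{4-[(E)-1,2-dichlorovinyloxy]-3,5-dimethoxyphenyl}pentadecanal | O=CCCCCCCCCCCCCCCc1cc(OC)c(O/C(Cl)=C\Cl)c(OC)c1 | intermediate (not isolated)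
9 | 2-[(E)-1,2-dichlorovinyloxy]-5-(hexadec-15-yn-1-yl)-1,3-dimethoxybenzene | C#CCCCCCCCCCCCCCCc1cc(OC)c(O/C(Cl)=C\Cl)c(OC)c1 | intermediate
10 | trichloroacetyl chloride | ClC(Cl)(Cl)C(Cl)=O | starting material
11 | dichloroketene | ClC(Cl)=C=O | intermediate (not isolated)
12 | 4,4-dichloro-3-(14-{4-[(E)-1,2-dichlorovinyloxy]-3,5-dimethoxyphenyl}tetradecyl)cyclobut-2-en-1-one | O=C1C=C(CCCCCCCCCCCCCCc2cc(OC)c(O/C(Cl)=C\Cl)c(OC)c2)C1(Cl)Cl | intermediate
13 | 3-(14-{4-[(E)-1,2-dichlorovinyloxy]-3,5-dimethoxyphenyl}tetradecyl)cyclobut-2-en-1-one | O=C1C=C(CCCCCCCCCCCCCCc2cc(OC)c(O/C(Cl)=C\Cl)c(OC)c2)C1 | intermediate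
14 | diisobutylaluminium 3-(14-{4-[(E)-1,2-dichlorovinyloxy]-3,5-dimethoxyphenyl}tetradecyl)cyclobut-2-en-1-olate (racemic) | CC(C)C[Al](CC(C)C)OC1C=C(CCCCCCCCCCCCCCc2cc(OC)c(O/C(Cl)=C\Cl)c(OC)c2)C1 | intermediate (not isolated)
15 | lithium acetylide of the aryl ethynyl ether, still O-bound to diisobutylaluminium at the cyclobutenol (racemic) | [Li]C#COc1c(OC)cc(CCCCCCCCCCCCCCC2=CC(O[Al](CC(C)C)CC(C)C)C2)cc1OC | intermediate (not isolated)
16 | 3-{14-[4-(ethynyloxy)-3,5-dimethoxyphenyl]tetradecyl}cyclobut-2-en-1-ol (racemic) | OC1C=C(CCCCCCCCCCCCCCc2cc(OC)c(OC#C)c(OC)c2)C1 | intermediate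
17 | 3-{14-[4-(ethynyloxy)-3,5-dimethoxyphenyl]tetradecyl}cyclobut-2-en-1-one | O=C1C=C(CCCCCCCCCCCCCCc2cc(OC)c(OC#C)c(OC)c2)C1 | intermediate (not isolated)
18 | 17-[4-(ethynyloxy)-3,5-dimethoxyphenyl]-3-methylideneheptadec-1-en-1-one (vinylketene) | O=C=CC(=C)CCCCCCCCCCCCCCc1cc(OC)c(OC#C)c(OC)c1 | intermediate (not isolated)
19 | macrocyclic [2+2] adduct: cyclobut-2-en-1-one whose C3 carries the ring-B oxygen and whose C4 carries the 1-methylidene end of the tetradecamethylene chain back to ring B (racemic) | O=C1C=C2Oc3c(OC)cc(CCCCCCCCCCCCCCC(=C)C12)cc3OC | intermediate (not isolated)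
20 | robustol ring-B di-O-methyl ether (3-hydroxy-5-alkylphenyl 2,6-dimethoxy-4-alkylphenyl ether, bridged by (CH2)14) | Oc1cc2cc(c1)Oc1c(OC)cc(cc1OC)CCCCCCCCCCCCCC2 | intermediate
21 | robustol | Oc1cc2cc(c1)Oc1c(O)cc(cc1O)CCCCCCCCCCCCCC2 | target

**Step count**
Total steps: 8. Longest linear sequence: 8 steps (1/2 → 21).

**Steps most likely to fail, with fallbacks**

Step 7, the macrocyclising benzannulation. The ynol ether may decompose, or the vinylketene may oligomerise, before the 22-membered ring closes. The fallback makes the arene and the macrocycle separately; it sets out from ester 4 and comes back at 20. Acylation of the dianion of pentane-2,4-dione (NaH, then n-BuLi, THF, 0 °C, excess) with 4 gives 20-(4-hydroxy-3,5-dimethoxyphenyl)icosane-2,4,6-trione F1. Aqueous KOH at rt closes ring A by intramolecular aldol condensation and enolisation to 5-[14-(4-hydroxy-3,5-dimethoxyphenyl)tetradecyl]benzene-1,3-diol F2. One equivalent of PhNTf2 with K2CO3 triflates one of the two equivalent, unhindered resorcinol hydroxyls to give 3-hydroxy-5-[14-(4-hydroxy-3,5-dimethoxyphenyl)tetradecyl]phenyl trifluoromethanesulfonate F3. Intramolecular C–O coupling of the ring-B phenol with the aryl triflate (Pd(OAc)2, 2-di-tert-butylphosphino-2',4',6'-triisopropylbiphenyl, K3PO4, toluene, 100 °C, 2 mM) then closes the macrocycle to 20.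

Step 6, the one-pot reduction and ynol ether formation. The metal cyclobutenolate may ring-open, or n-BuLi may act unselectively. The fallback isolates and protects the alcohol; it sets out from 13 and comes back at 16. Luche reduction (NaBH4, CeCl3·7H2O, MeOH, −20 °C) gives 3-(14-{4-[(E)-1,2-dichlorovinyloxy]-3,5-dimethoxyphenyl}tetradecyl)cyclobut-2-en-1-ol F4. TBSCl and imidazole give its tert-butyldimethylsilyl ether F5, which has no oxy-anion to drive ring opening. n-BuLi (2.5 equiv, THF, −78 °C) then gives tert-butyl(3-{14-[4-(ethynyloxy)-3,5-dimethoxyphenyl]tetradecyl}cyclobut-2-en-1-yloxy)dimethylsilane F6. TBAF buffered with AcOH at 0 °C removes the silyl group to give 16.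

Step 4, the dichloroketene–alkyne cycloaddition. Terminal alkynes are only moderate ketenophiles, and ZnCl2 may attack the electron-rich arene. The fallback builds the four-membered ring on an enol ether made directly from the ester carbon; it sets out from 6 and comes back at 13. Methylenation of the ester with Cp2TiMe2 (toluene, 70 °C) gives 2-[(E)-1,2-dichlorovinyloxy]-1,3-dimethoxy-5-(15-methoxyhexadec-15-en-1-yl)benzene F7. Dichloroketene (Cl3CCOCl, Zn–Cu couple, Et2O) adds to this far more reactive enol ether to give 2,2-dichloro-3-methoxy-3-(14-{4-[(E)-1,2-dichlorovinyloxy]-3,5-dimethoxyphenyl}tetradecyl)cyclobutan-1-one F8. Zn/AcOH gives 3-methoxy-3-(14-{4-[(E)-1,2-dichlorovinyloxy]-3,5-dimethoxyphenyl}tetradecyl)cyclobutan-1-one F9, and β-elimination of methanol (Et3N, or silica gel) gives 13.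

Further compounds
F1 | step 7 | 20-(4-hydroxy-3,5-dimethoxyphenyl)icosane-2,4,6-trione | CC(=O)CC(=O)CC(=O)CCCCCCCCCCCCCCc1cc(OC)c(O)c(OC)c1
F2 | step 7 | 5-[14-(4-hydroxy-3,5-dimethoxyphenyl)tetradecyl]benzene-1,3-diol | Oc1cc(O)cc(CCCCCCCCCCCCCCc2cc(OC)c(O)c(OC)c2)c1
F3 | step 7 | 3-hydroxy-5-[14-(4-hydroxy-3,5-dimethoxyphenyl)tetradecyl]phenyl trifluoromethanesulfonate | Oc1cc(OS(=O)(=O)C(F)(F)F)cc(CCCCCCCCCCCCCCc2cc(OC)c(O)c(OC)c2)c1
F4 | step 6 | 3-(14-{4-[(E)-1,2-dichlorovinyloxy]-3,5-dimethoxyphenyl}tetradecyl)cyclobut-2-en-1-ol (racemic) | OC1C=C(CCCCCCCCCCCCCCc2cc(OC)c(O/C(Cl)=C\Cl)c(OC)c2)C1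
F5 | step 6 | tert-butyldimethylsilyl ether of F4 (racemic) | CC(C)(C)[Si](C)(C)OC1C=C(CCCCCCCCCCCCCCc2cc(OC)c(O/C(Cl)=C\Cl)c(OC)c2)C1
F6 | step 6 | tert-butyl(3-{14-[4-(ethynyloxy)-3,5-dimethoxyphenyl]tetradecyl}cyclobut-2-en-1-yloxy)dimethylsilane (racemic) | CC(C)(C)[Si](C)(C)OC1C=C(CCCCCCCCCCCCCCc2cc(OC)c(OC#C)c(OC)c2)C1
F7 | step 4 | 2-[(E)-1,2-dichlorovinyloxy]-1,3-dimethoxy-5-(15-methoxyhexadec-15-en-1-yl)benzene | C=C(OC)CCCCCCCCCCCCCCc1cc(OC)c(O/C(Cl)=C\Cl)c(OC)c1
F8 | step 4 | 2,2-dichloro-3-methoxy-3-(14-{4-[(E)-1,2-dichlorovinyloxy]-3,5-dimethoxyphenyl}tetradecyl)cyclobutan-1-one (racemic) | O=C1CC(OC)(CCCCCCCCCCCCCCc2cc(OC)c(O/C(Cl)=C\Cl)c(OC)c2)C1(Cl)Cl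
F9 | step 4 | 3-methoxy-3-(14-{4-[(E)-1,2-dichlorovinyloxy]-3,5-dimethoxyphenyl}tetradecyl)cyclobutan-1-one | O=C1CC(OC)(CCCCCCCCCCCCCCc2cc(OC)c(O/C(Cl)=C\Cl)c(OC)c2)C1
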